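The ten-membered carbocycle (C1–C10) is disconnected at C9–C10. Because C9 is a carbinol flanking the C1=C10 enoate, C10 can enter as an alkyne carbon that attacks a C9 aldehyde: one chromium-mediated iodoalkyne–aldehyde coupling forms the C9–C10 bond, closes the ring and creates the C9 stereocentre, and the resulting ring alkyne later gives the ring-cis C1=C10 alkene when hydrogen and the ester carbon are added syn. The precursor is an open-chain C9 aldehyde carrying the C6–C8 stereotriad (from (S)-malate), the C4=C5 alkene with C3 cis to C6 and a C10 iodoalkyne, with O8 as PMB ether, O6 and O12 as TBS ethers and O15 as a TBDPS ether.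

Key step: step 19

Remark (numbering): atoms are discussed with the germacrane locants of the target (ring C1–C10; C11–C13 on C7; C14 the ester carbon on C10; C15 the oxymethyl carbon on C4). Open-chain intermediates carry systematic names with their own chain locants; ring compounds (29 onwards) are named with germacrane locants. CIP descriptors change with the protecting groups although no centre is inverted.
Remark (abbreviations): PMB = 4-methoxybenzyl, TBS = tert-butyldimethylsilyl, TBDPS = tert-butyldiphenylsilyl; TBSO, TBDPSO, PMBO are the corresponding ether substituents.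
Remark (acetal): the dioxolane acetal carbon of 6–24 is carried as a mixture of epimers, which converge in step 16.
Remark (starting material): 21 is taken as a catalogue compound; it is also available in one step from but-3-yn-1-ol.

Step 1
Reactants: 1 dimethyl (S)-malate; 2 allyl bromide
Product: 4 dimethyl (2S,3R)-2-hydroxy-3-(prop-2-en-1-yl)butanedioate, via dilithium alkoxide–enolate 3 (not isolated)
Conditions: LiN(SiMe3)2 (2.2 equiv), THF, −78 to −20 °C; then 2, −78 to −10 °C; NH4Cl (aq)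
Reagents that add atoms: none
Why: Fráter–Seebach alkylation, in which the chelated lithium alkoxide–enolate is allylated on the face away from the alkoxide-bearing carbon, so that the new C7 centre (3R) is set anti to the C8 hydroxyl inherited from (S)-malate and the minor syn isomer can be removed by chromatography.

Step 2
Reactants: 4 dimethyl (2S,3R)-2-hydroxy-3-(prop-2-en-1-yl)butanedioate
Product: 5 methyl (2R)-2-[(1S)-1,2-dihydroxyethyl]pent-4-enoate
Conditions: BH3·SMe2 (1.0 equiv), NaBH4 (5 mol%), THF, 0 °C to rt; then MeOH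
Reagents that add atoms: none
Why: Hydroxyl-directed chemoselective borane reduction, in which the alkoxyborane formed at O8 delivers hydride through a five-membered chelate only to the adjacent C9 ester, the single equivalent of borane being consumed by the hydroxyl group and that ester before it can hydroborate the terminal alkene or reduce the C6 ester, with no stereocentre affected.

Step 3
Reactants: 5 methyl (2R)-2-[(1S)-1,2-dihydroxyethyl]pent-4-enoate
Product: 6 methyl (2R)-2-[(4S)-2-(4-methoxyphenyl)-1,3-dioxolan-4-yl]pent-4-enoate (both acetal epimers)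
Conditions: 4-MeOC6H4CH(OMe)2, PPTS (cat.), CH2Cl2, rt
Reagents that add atoms: 4-methoxybenzaldehyde dimethyl acetal, `COc1ccc(C(OC)OC)cc1`
Why: Acid-catalysed transacetalisation closes the five-membered dioxolane on the 1,2-diol faster than the diol ester lactonises, masking O8 and O9 together in a form that later opens to the O8 PMB ether, the acetal carbon being the only new and stereochemically irrelevant centre.

Step 4
Reactants: 6 methyl (2R)-2-[(4S)-2-(4-methoxyphenyl)-1,3-dioxolan-4-yl]pent-4-enoate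
Product: 7 (2R)-N-methoxy-2-[(4S)-2-(4-methoxyphenyl)-1,3-dioxolan-4-yl]-N-methylpent-4-enamide
Conditions: MeNH(OMe)·HCl, i-PrMgCl, THF, −20 to 0 °C
Reagents that add atoms: N,O-dimethylhydroxylamine hydrochloride, `CNOC.Cl`
Why: Weinreb amide formation by aminolysis of the methyl ester with the magnesium amide of N,O-dimethylhydroxylamine, which proceeds at low temperature without enolising C7 or disturbing the acetal.

Step 5
Reactants: 8 propargyl alcohol
Product: 9 tert-butyl(diphenyl)(prop-2-yn-1-yloxy)silane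
Conditions: TBDPSCl, imidazole, CH2Cl2, 0 °C to rt
Reagents that add atoms: tert-butyl(chloro)diphenylsilane, `CC(C)(C)[Si](Cl)(c1ccccc1)c1ccccc1`
Why: Imidazole-promoted silylation of a primary alcohol gives the C5–C4–C15 unit with O15 in the one silyl ether that is meant to outlast both TBS ethers at the end.

Step 6
Reactants: 7 (2R)-N-methoxy-2-[(4S)-2-(4-methoxyphenyl)-1,3-dioxolan-4-yl]-N-methylpent-4-enamide; 9 tert-butyl(diphenyl)(prop-2-yn-1-yloxy)silane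
Product: 11 (5R)-1-(TBDPSO)-5-[(4S)-2-(4-methoxyphenyl)-1,3-dioxolan-4-yl]oct-7-en-2-yn-4-one, via lithium acetylide 10 (not isolated)
Conditions: 9, n-BuLi, THF, −78 °C; then 7, −78 to 0 °C; NH4Cl (aq)
Reagents that add atoms: none
Why: Acylation of a lithium acetylide by a Weinreb amide, whose chelated tetrahedral adduct survives until work-up and therefore gives the C6 ynone without over-addition and without epimerising C7.

Step 7
Reactants: 11 (5R)-1-(TBDPSO)-5-[(4S)-2-(4-methoxyphenyl)-1,3-dioxolan-4-yl]oct-7-en-2-yn-4-one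
Product: 12 (4S,5S)-1-(TBDPSO)-5-[(4S)-2-(4-methoxyphenyl)-1,3-dioxolan-4-yl]oct-7-en-2-yn-4-ol
Conditions: Ru(p-cymene)[(S,S)-TsDPEN] (2 mol%), i-PrOH, rt
Reagents that add atoms: none
Why: Noyori-type asymmetric transfer hydrogenation of an alkynyl ketone, in which the (S,S)-diamine catalyst treats the alkynyl group as it treats an aryl group and delivers hydride to give the (S)-propargylic carbinol, so that C6 is set by the catalyst and not by the adjacent C7 centre.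

Step 8
Reactants: 12 (4S,5S)-1-(TBDPSO)-5-[(4S)-2-(4-methoxyphenyl)-1,3-dioxolan-4-yl]oct-7-en-2-yn-4-ol
Product: 14 (2Z,4S,5S)-1-(TBDPSO)-2-iodo-5-[(4S)-2-(4-methoxyphenyl)-1,3-dioxolan-4-yl]octa-2,7-dien-4-ol, via cyclic sodium alkenylalanate 13 (not isolated)
Conditions: NaAlH2(OCH2CH2OMe)2, THF, 0 °C; then I2, THF, −78 °C
Reagents that add atoms: iodine, `[I][I]`
Why: Hydroxyl-directed trans-hydroalumination of the propargylic alkoxide gives a five-membered alanate with hydrogen on C5 and aluminium on C4 cis to C6, and iodinolysis with retention then gives the (Z)-iodoalkene in which C15 is trans to C6, the geometry the ring needs.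

Step 9
Reactants: 14 (2Z,4S,5S)-1-(TBDPSO)-2-iodo-5-[(4S)-2-(4-methoxyphenyl)-1,3-dioxolan-4-yl]octa-2,7-dien-4-ol
Product: 15 (2Z,4S,5R)-4-(TBSO)-1-(TBDPSO)-2-iodo-5-[(4S)-2-(4-methoxyphenyl)-1,3-dioxolan-4-yl]octa-2,7-diene
Conditions: TBSOTf, 2,6-lutidine, CH2Cl2, −78 °C
Reagents that add atoms: tert-butyldimethylsilyl triflate, `CC(C)(C)[Si](C)(C)OS(=O)(=O)C(F)(F)F`
Why: Silyl triflate silylation of the hindered secondary allylic alcohol under cold, lutidine-buffered conditions that leave the acetal intact.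

Step 10
Reactants: 15 (2Z,4S,5R)-4-(TBSO)-1-(TBDPSO)-2-iodo-5-[(4S)-2-(4-methoxyphenyl)-1,3-dioxolan-4-yl]octa-2,7-diene
Product: 17 (3R,4S,5Z)-4-(TBSO)-7-(TBDPSO)-6-iodo-3-[(4S)-2-(4-methoxyphenyl)-1,3-dioxolan-4-yl]hept-5-enal, via vicinal diol 16 (not isolated)
Conditions: OsO4 (2 mol%), NaIO4, 2,6-lutidine, dioxane–H2O, rt
Reagents that add atoms: osmium tetroxide, `O=[Os](=O)(=O)=O`; sodium periodate, `[Na+].[O-]I(=O)(=O)=O`
Why: Lemieux–Johnson oxidative cleavage, in which OsO4 dihydroxylates the unhindered monosubstituted alkene in preference to the hindered, electron-poor iodoalkene and periodate cleaves the diol to the C12 aldehyde while 2,6-lutidine suppresses over-oxidation.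

Step 11
Reactants: 17 (3R,4S,5Z)-4-(TBSO)-7-(TBDPSO)-6-iodo-3-[(4S)-2-(4-methoxyphenyl)-1,3-dioxolan-4-yl]hept-5-enal
Product: 18 (3R,4S,5Z)-4-(TBSO)-7-(TBDPSO)-6-iodo-3-[(4S)-2-(4-methoxyphenyl)-1,3-dioxolan-4-yl]-2-methylidenehept-5-enal
Conditions: CH2O (37% aq), pyrrolidine (10 mol%), EtCO2H (10 mol%), i-PrOH, 45 °C
Reagents that add atoms: formaldehyde, `C=O`
Why: Amine-catalysed Mannich condensation of the aldehyde with formaldehyde followed by elimination of the amine (organocatalytic α-methylenation) installs C13 on C11 under nearly neutral conditions that spare the acetal and silyl ethers and cannot epimerise C7, which is not vinylogously acidic.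

Step 12
Reactants: 18 (3R,4S,5Z)-4-(TBSO)-7-(TBDPSO)-6-iodo-3-[(4S)-2-(4-methoxyphenyl)-1,3-dioxolan-4-yl]-2-methylidenehept-5-enal
Product: 19 (3R,4S,5Z)-4-(TBSO)-7-(TBDPSO)-6-iodo-3-[(4S)-2-(4-methoxyphenyl)-1,3-dioxolan-4-yl]-2-methylidenehept-5-en-1-ol
Conditions: NaBH4, CeCl3·7H2O, MeOH, −40 °C
Reagents that add atoms: none
Why: Luche reduction gives clean 1,2-reduction of the 2-substituted acrolein to the C12 allylic alcohol without conjugate reduction.

Step 13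
Reactants: 19 (3R,4S,5Z)-4-(TBSO)-7-(TBDPSO)-6-iodo-3-[(4S)-2-(4-methoxyphenyl)-1,3-dioxolan-4-yl]-2-methylidenehept-5-en-1-ol
Product: 20 (3R,4S,5Z)-1,4-bis(TBSO)-7-(TBDPSO)-6-iodo-3-[(4S)-2-(4-methoxyphenyl)-1,3-dioxolan-4-yl]-2-methylidenehept-5-ene
Conditions: TBSCl, imidazole, DMF, rt
Reagents that add atoms: tert-butyldimethylsilyl chloride, `CC(C)(C)[Si](C)(C)Cl`
Why: Routine silylation of the primary allylic alcohol, so that O12 and O6 carry the same silyl group and can later be released together.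

Step 14
Reactants: 21 4-(trimethylsilyl)but-3-yn-1-ol
Product: 22 (4-iodobut-1-yn-1-yl)trimethylsilane
Conditions: I2, PPh3, imidazole, CH2Cl2, 0 °C to rt
Reagents that add atoms: iodine, `[I][I]`
Why: Appel-type iodination of a primary alcohol through its alkoxyphosphonium iodide gives the C3–C2–C1≡C10 unit as a primary iodide ready for zinc insertion.

Step 15
Reactants: 20 (3R,4S,5Z)-1,4-bis(TBSO)-7-(TBDPSO)-6-iodo-3-[(4S)-2-(4-methoxyphenyl)-1,3-dioxolan-4-yl]-2-methylidenehept-5-ene; 22 (4-iodobut-1-yn-1-yl)trimethylsilane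
Product: 24 (3R,4R,5E)-1,4-bis(TBSO)-6-(TBDPSOCH2)-3-[(4S)-2-(4-methoxyphenyl)-1,3-dioxolan-4-yl]-2-methylidene-10-(trimethylsilyl)dec-5-en-9-yne, via [4-(trimethylsilyl)but-3-yn-1-yl]zinc iodide 23 (not isolated)
Conditions: 22, Zn dust, LiCl, THF, 40 °C; then 20, PdCl2(dppf) (5 mol%), THF, 50 °C
Reagents that add atoms: none
Why: Negishi alkyl–alkenyl coupling, in which zinc inserts into the primary C–I bond and the alkylzinc iodide transmetalates to the alkenylpalladium formed from 20, the bidentate ligand favouring reductive elimination over β-hydride elimination and the alkene geometry being retained so that C3 ends up cis to C6.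

Step 16
Reactants: 24 (3R,4R,5E)-1,4-bis(TBSO)-6-(TBDPSOCH2)-3-[(4S)-2-(4-methoxyphenyl)-1,3-dioxolan-4-yl]-2-methylidene-10-(trimethylsilyl)dec-5-en-9-yne
Product: 25 (2S,3R,4R,5E)-4-(TBSO)-3-[3-(TBSO)prop-1-en-2-yl]-6-(TBDPSOCH2)-2-(PMBO)-10-(trimethylsilyl)dec-5-en-9-yn-1-ol
Conditions: i-Bu2AlH, CH2Cl2, −78 to 0 °C; Rochelle salt (aq)
Reagents that add atoms: none
Why: Regioselective reductive opening of the 4-methoxybenzylidene acetal, in which aluminium coordinates the less hindered primary oxygen O9, that C–O bond ionises and hydride reduces the oxocarbenium ion, leaving the PMB ether on the secondary O8 and freeing the C9 alcohol.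

Step 17
Reactants: 25 (2S,3R,4R,5E)-4-(TBSO)-3-[3-(TBSO)prop-1-en-2-yl]-6-(TBDPSOCH2)-2-(PMBO)-10-(trimethylsilyl)dec-5-en-9-yn-1-ol
Product: 26 (2S,3R,4R,5E)-4-(TBSO)-3-[3-(TBSO)prop-1-en-2-yl]-6-(TBDPSOCH2)-2-(PMBO)-10-(trimethylsilyl)dec-5-en-9-ynal
Conditions: Dess–Martin periodinane, NaHCO3, CH2Cl2, 0 °C to rt
Reagents that add atoms: none
Why: Buffered Dess–Martin oxidation converts the primary alcohol into the α-alkoxy aldehyde under non-basic conditions that do not epimerise C8.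

Step 18
Reactants: 26 (2S,3R,4R,5E)-4-(TBSO)-3-[3-(TBSO)prop-1-en-2-yl]-6-(TBDPSOCH2)-2-(PMBO)-10-(trimethylsilyl)dec-5-en-9-ynal
Product: 27 (2S,3R,4R,5E)-4-(TBSO)-3-[3-(TBSO)prop-1-en-2-yl]-6-(TBDPSOCH2)-10-iodo-2-(PMBO)dec-5-en-9-ynal
Conditions: NIS, AgNO3 (10 mol%), DMF, rt, dark
Reagents that add atoms: N-iodosuccinimide, `O=C1CCC(=O)N1I`
Why: Silver-catalysed iododesilylation, in which the silver acetylide formed from the alkynylsilane is iodinated by N-iodosuccinimide, is placed after the oxidation so that no free hydroxyl is present to undergo iodoetherification with the 1,1-disubstituted alkene.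

Step 19
Reactants: 27 (2S,3R,4R,5E)-4-(TBSO)-3-[3-(TBSO)prop-1-en-2-yl]-6-(TBDPSOCH2)-10-iodo-2-(PMBO)dec-5-en-9-ynal
Product: 29 (4E,6R,7R,8S,9S)-6-(TBSO)-7-[3-(TBSO)prop-1-en-2-yl]-4-(TBDPSOCH2)-8-(PMBO)cyclodec-4-en-1(10)-yn-9-ol, via alkynylchromium dichloride 28 (not isolated)
Conditions: CrCl2 (10 equiv), NiCl2 (0.1 equiv), degassed THF, rt, slow addition of 27 (final 2 mM)
Reagents that add atoms: none
Why: Nozaki–Hiyama–Kishi alkynylation: zerovalent nickel formed in situ inserts into the C10–I bond, the alkynyl group passes to chromium, and the alkynylchromium species (trivalent chromium) adds to the C9 aldehyde to give a chromium alkoxide, the closest known reaction type being the chromium-mediated iodoalkyne–aldehyde closure of medium-ring cycloalkynols. The ten-membered ring C1–C10 closes by intramolecular carbonyl addition of C10 to C9 (10-exo-trig), which the linear alkyne and the ring-cis C4=C5 alkene allow without severe transannular strain. The new C9 centre is controlled by C8: chelation of the aldehyde oxygen and the O8 PMB ether to chromium fixes the C8–C9 rotamer, and closure onto the face flanked by H8 should give the 8,9-syn (9S) carbinol. The step needs cyclisation to win over oligomerisation, which slow addition at about 2 mM and the folded C6–C8 stereotriad should secure, and it needs chemoselectivity, which the low basicity of the organochromium reagent secures by leaving the epimerisable C8 centre, the silyl ethers and both alkenes untouched.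

Step 20
Reactants: 29 (4E,6R,7R,8S,9S)-6-(TBSO)-7-[3-(TBSO)prop-1-en-2-yl]-4-(TBDPSOCH2)-8-(PMBO)cyclodec-4-en-1(10)-yn-9-ol
Product: 31 (1(10)E,4E,6R,7R,8S,9R)-10-iodo-6-(TBSO)-7-[3-(TBSO)prop-1-en-2-yl]-4-(TBDPSOCH2)-8-(PMBO)cyclodeca-1(10),4-dien-9-ol, via vinylstannane 30 (not isolated)
Conditions: Bu3SnH, PdCl2(PPh3)2 (5 mol%), THF, 0 °C; then I2, 0 °C
Reagents that add atoms: iodine, `[I][I]`
Why: Palladium-catalysed syn-hydrostannation, in which the free C9 hydroxyl directs tin to the nearer alkyne carbon C10 and hydrogen to C1, followed by iododestannylation with retention, so that syn addition across the ring alkyne can only give the ring-cis C1=C10 alkene with iodine trans to C2.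

Step 21
Reactants: 31 (1(10)E,4E,6R,7R,8S,9R)-10-iodo-6-(TBSO)-7-[3-(TBSO)prop-1-en-2-yl]-4-(TBDPSOCH2)-8-(PMBO)cyclodeca-1(10),4-dien-9-ol
Product: 32 methyl (1(10)E,4E,6R,7R,8S,9S)-9-hydroxy-6-(TBSO)-7-[3-(TBSO)prop-1-en-2-yl]-4-(TBDPSOCH2)-8-(PMBO)cyclodeca-1(10),4-diene-10-carboxylate
Conditions: PdCl2(PPh3)2 (10 mol%), CO (1 atm), Et3N, MeOH–DMF, 55 °C
Reagents that add atoms: carbon monoxide, `[C-]#[O+]`; methanol, `CO`
Why: Palladium-catalysed methoxycarbonylation (oxidative addition into the C–I bond with retention, CO insertion and methanolysis of the acylpalladium) installs C14 on C10 with the alkene geometry intact, the hydroxyl being left free so that no β-acetoxy elimination from the alkenylpalladium can occur.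

Step 22
Reactants: 32 methyl (1(10)E,4E,6R,7R,8S,9S)-9-hydroxy-6-(TBSO)-7-[3-(TBSO)prop-1-en-2-yl]-4-(TBDPSOCH2)-8-(PMBO)cyclodeca-1(10),4-diene-10-carboxylate
Product: 33 methyl (1(10)E,4E,6R,7R,8S,9S)-9-acetoxy-6-(TBSO)-7-[3-(TBSO)prop-1-en-2-yl]-4-(TBDPSOCH2)-8-(PMBO)cyclodeca-1(10),4-diene-10-carboxylate
Conditions: Ac2O, pyridine, DMAP (cat.), CH2Cl2, 0 °C to rt
Reagents that add atoms: acetic anhydride, `CC(=O)OC(C)=O`
Why: Nucleophile-catalysed acylation of the secondary allylic alcohol installs the C9 acetate with retention at C9.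

Step 23
Reactants: 33 methyl (1(10)E,4E,6R,7R,8S,9S)-9-acetoxy-6-(TBSO)-7-[3-(TBSO)prop-1-en-2-yl]-4-(TBDPSOCH2)-8-(PMBO)cyclodeca-1(10),4-diene-10-carboxylate
Product: 34 methyl (1(10)E,4E,6R,7R,8S,9S)-9-acetoxy-8-hydroxy-6-(TBSO)-7-[3-(TBSO)prop-1-en-2-yl]-4-(TBDPSOCH2)cyclodeca-1(10),4-diene-10-carboxylate
Conditions: DDQ, CH2Cl2–pH 7 buffer, 0 °C
Reagents that add atoms: none
Why: Oxidative PMB cleavage, in which DDQ abstracts hydride from the electron-rich benzylic position and water hydrolyses the oxocarbenium ion, frees O8 under neutral conditions that leave silyl ethers, esters and alkenes alone and give the neighbouring acetate no base with which to migrate.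

Step 24
Reactants: 34 methyl (1(10)E,4E,6R,7R,8S,9S)-9-acetoxy-8-hydroxy-6-(TBSO)-7-[3-(TBSO)prop-1-en-2-yl]-4-(TBDPSOCH2)cyclodeca-1(10),4-diene-10-carboxylate
Product: 35 methyl (1(10)E,4E,6R,7R,8S,9S)-9-acetoxy-8-(methacryloyloxy)-6-(TBSO)-7-[3-(TBSO)prop-1-en-2-yl]-4-(TBDPSOCH2)cyclodeca-1(10),4-diene-10-carboxylate
Conditions: methacrylic anhydride, Et3N, DMAP (cat.), CH2Cl2, 0 °C to rt
Reagents that add atoms: methacrylic anhydride, `C=C(C)C(=O)OC(=O)C(C)=C`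
Why: DMAP-catalysed acylation of the C8 hydroxyl by the anhydride should outpace acetyl migration from O9 and installs the methacrylate with retention at C8.

Step 25
Reactants: 35 methyl (1(10)E,4E,6R,7R,8S,9S)-9-acetoxy-8-(methacryloyloxy)-6-(TBSO)-7-[3-(TBSO)prop-1-en-2-yl]-4-(TBDPSOCH2)cyclodeca-1(10),4-diene-10-carboxylate
Product: 36 methyl (1(10)E,4E,6R,7S,8S,9S)-9-acetoxy-6-hydroxy-7-(3-hydroxyprop-1-en-2-yl)-8-(methacryloyloxy)-4-(TBDPSOCH2)cyclodeca-1(10),4-diene-10-carboxylate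
Conditions: HF·pyridine, pyridine, THF, 0 °C to rt
Reagents that add atoms: none
Why: Pyridine-buffered acidic fluoride cleaves the primary and the secondary TBS ether faster than the more acid-stable primary TBDPS ether, freeing O6 and O12 while O15 stays protected and the esters are untouched.

Step 26
Reactants: 36 methyl (1(10)E,4E,6R,7S,8S,9S)-9-acetoxy-6-hydroxy-7-(3-hydroxyprop-1-en-2-yl)-8-(methacryloyloxy)-4-(TBDPSOCH2)cyclodeca-1(10),4-diene-10-carboxylate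
Product: 39 methyl (1(10)E,4E,6R,7S,8S,9S)-9-acetoxy-8-(methacryloyloxy)-15-(TBDPSO)germacra-1(10),4,11(13)-trien-12,6-olid-14-oate, via hydroxy enal 37 (not isolated), via lactol 38 (not isolated)
Conditions: TEMPO (20 mol%), PhI(OAc)2 (3 equiv), CH2Cl2, rt
Reagents that add atoms: none
Why: Oxoammonium-mediated oxidative lactonisation, in which the primary allylic C12 alcohol is oxidised in preference to the secondary C6 alcohol, the aldehyde is trapped by O6 as the lactol and this is oxidised on to the trans-fused α-methylene γ-lactone, the C6 and C7 centres being unchanged.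

Step 27
Reactants: 39 methyl (1(10)E,4E,6R,7S,8S,9S)-9-acetoxy-8-(methacryloyloxy)-15-(TBDPSO)germacra-1(10),4,11(13)-trien-12,6-olid-14-oate
Product: 40 methyl (1(10)E,4E,6R,7S,8S,9S)-9-acetoxy-15-hydroxy-8-(methacryloyloxy)germacra-1(10),4,11(13)-trien-12,6-olid-14-oate (CNP0179134.2)
Conditions: HF·pyridine (excess), THF, rt
Reagents that add atoms: none
Why: Fluoride-mediated cleavage of the remaining TBDPS ether under acidic, non-nucleophilic conditions releases the C15 alcohol without acyl migration or conjugate addition to the α-methylene lactone.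

Compound list

1 | dimethyl (S)-malate | `COC(=O)C[C@H](O)C(=O)OC` | starting material
2 | allyl bromide | `C=CCBr` | starting material
3 | dilithium alkoxide–enolate of 1 (not isolated) | `COC(O[Li])=C[C@H](O[Li])C(=O)OC` | intermediate
4 | dimethyl (2S,3R)-2-hydroxy-3-(prop-2-en-1-yl)butanedioate | `COC(=O)[C@@H](O)[C@@H](CC=C)C(=O)OC` | intermediate
5 | methyl (2R)-2-[(1S)-1,2-dihydroxyethyl]pent-4-enoate | `OC[C@@H](O)[C@@H](CC=C)C(=O)OC` | intermediate
6 | methyl (2R)-2-[(4S)-2-(4-methoxyphenyl)-1,3-dioxolan-4-yl]pent-4-enoate | `COC(=O)[C@H](CC=C)[C@H]1COC(c2ccc(OC)cc2)O1` | intermediate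
7 | (2R)-N-methoxy-2-[(4S)-2-(4-methoxyphenyl)-1,3-dioxolan-4-yl]-N-methylpent-4-enamide | `CON(C)C(=O)[C@H](CC=C)[C@H]1COC(c2ccc(OC)cc2)O1` | intermediate
8 | propargyl alcohol | `C#CCO` | starting material
9 | tert-butyl(diphenyl)(prop-2-yn-1-yloxy)silane | `C#CCO[Si](c1ccccc1)(c1ccccc1)C(C)(C)C` | intermediate
10 | lithium acetylide of 9 (not isolated) | `[Li]C#CCO[Si](c1ccccc1)(c1ccccc1)C(C)(C)C` | intermediate
11 | (5R)-1-(TBDPSO)-5-[(4S)-2-(4-methoxyphenyl)-1,3-dioxolan-4-yl]oct-7-en-2-yn-4-one | `CC(C)(C)[Si](c1ccccc1)(c1ccccc1)OCC#CC(=O)[C@H](CC=C)[C@H]1COC(c2ccc(OC)cc2)O1` | intermediate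
12 | (4S,5S)-1-(TBDPSO)-5-[(4S)-2-(4-methoxyphenyl)-1,3-dioxolan-4-yl]oct-7-en-2-yn-4-ol | `CC(C)(C)[Si](c1ccccc1)(c1ccccc1)OCC#C[C@@H](O)[C@H](CC=C)[C@H]1COC(c2ccc(OC)cc2)O1` | intermediate
13 | cyclic sodium alkenylalanate from 12 (O6–Al–C4 five-membered ring, H on C5; not isolated) | `[Na+].COCCO[Al-]1(OCCOC)O[C@@H]([C@H](CC=C)[C@H]2COC(c3ccc(OC)cc3)O2)C=C1CO[Si](c4ccccc4)(c5ccccc5)C(C)(C)C` | intermediate
14 | (2Z,4S,5S)-1-(TBDPSO)-2-iodo-5-[(4S)-2-(4-methoxyphenyl)-1,3-dioxolan-4-yl]octa-2,7-dien-4-ol | `CC(C)(C)[Si](c1ccccc1)(c1ccccc1)OC/C(I)=C/[C@@H](O)[C@H](CC=C)[C@H]1COC(c2ccc(OC)cc2)O1` | intermediate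
15 | (2Z,4S,5R)-4-(TBSO)-1-(TBDPSO)-2-iodo-5-[(4S)-2-(4-methoxyphenyl)-1,3-dioxolan-4-yl]octa-2,7-diene | `CC(C)(C)[Si](c1ccccc1)(c1ccccc1)OC/C(I)=C/[C@@H](O[Si](C)(C)C(C)(C)C)[C@H](CC=C)[C@H]1COC(c2ccc(OC)cc2)O1` | intermediate
16 | 7,8-diol of 15 (not isolated) | `CC(C)(C)[Si](c1ccccc1)(c1ccccc1)OC/C(I)=C/[C@@H](O[Si](C)(C)C(C)(C)C)[C@H](CC(O)CO)[C@H]1COC(c2ccc(OC)cc2)O1` | intermediate
17 | (3R,4S,5Z)-4-(TBSO)-7-(TBDPSO)-6-iodo-3-[(4S)-2-(4-methoxyphenyl)-1,3-dioxolan-4-yl]hept-5-enal | `CC(C)(C)[Si](c1ccccc1)(c1ccccc1)OC/C(I)=C/[C@@H](O[Si](C)(C)C(C)(C)C)[C@H](CC=O)[C@H]1COC(c2ccc(OC)cc2)O1` | intermediate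
18 | (3R,4S,5Z)-4-(TBSO)-7-(TBDPSO)-6-iodo-3-[(4S)-2-(4-methoxyphenyl)-1,3-dioxolan-4-yl]-2-methylidenehept-5-enal | `CC(C)(C)[Si](c1ccccc1)(c1ccccc1)OC/C(I)=C/[C@@H](O[Si](C)(C)C(C)(C)C)[C@H](C(=C)C=O)[C@H]1COC(c2ccc(OC)cc2)O1` | intermediate
19 | (3R,4S,5Z)-4-(TBSO)-7-(TBDPSO)-6-iodo-3-[(4S)-2-(4-methoxyphenyl)-1,3-dioxolan-4-yl]-2-methylidenehept-5-en-1-ol | `CC(C)(C)[Si](c1ccccc1)(c1ccccc1)OC/C(I)=C/[C@@H](O[Si](C)(C)C(C)(C)C)[C@H](C(=C)CO)[C@H]1COC(c2ccc(OC)cc2)O1` | intermediate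
20 | (3R,4S,5Z)-1,4-bis(TBSO)-7-(TBDPSO)-6-iodo-3-[(4S)-2-(4-methoxyphenyl)-1,3-dioxolan-4-yl]-2-methylidenehept-5-ene | `CC(C)(C)[Si](c1ccccc1)(c1ccccc1)OC/C(I)=C/[C@@H](O[Si](C)(C)C(C)(C)C)[C@H](C(=C)CO[Si](C)(C)C(C)(C)C)[C@H]1COC(c2ccc(OC)cc2)O1` | intermediate
21 | 4-(trimethylsilyl)but-3-yn-1-ol | `C[Si](C)(C)C#CCCO` | starting material
22 | (4-iodobut-1-yn-1-yl)trimethylsilane | `C[Si](C)(C)C#CCCI` | intermediate
23 | [4-(trimethylsilyl)but-3-yn-1-yl]zinc iodide (not isolated) | `C[Si](C)(C)C#CCC[Zn]I` | intermediate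
24 | (3R,4R,5E)-1,4-bis(TBSO)-6-(TBDPSOCH2)-3-[(4S)-2-(4-methoxyphenyl)-1,3-dioxolan-4-yl]-2-methylidene-10-(trimethylsilyl)dec-5-en-9-yne | `C1OC(c2ccc(OC)cc2)O[C@H]1[C@@H](C(=C)CO[Si](C)(C)C(C)(C)C)[C@H](O[Si](C)(C)C(C)(C)C)/C=C(/CO[Si](c3ccccc3)(c3ccccc3)C(C)(C)C)CCC#C[Si](C)(C)C` | intermediate
25 | (2S,3R,4R,5E)-4-(TBSO)-3-[3-(TBSO)prop-1-en-2-yl]-6-(TBDPSOCH2)-2-(PMBO)-10-(trimethylsilyl)dec-5-en-9-yn-1-ol | `OC[C@@H](OCc1ccc(OC)cc1)[C@@H](C(=C)CO[Si](C)(C)C(C)(C)C)[C@H](O[Si](C)(C)C(C)(C)C)/C=C(/CO[Si](c1ccccc1)(c1ccccc1)C(C)(C)C)CCC#C[Si](C)(C)C` | intermediate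
26 | (2S,3R,4R,5E)-4-(TBSO)-3-[3-(TBSO)prop-1-en-2-yl]-6-(TBDPSOCH2)-2-(PMBO)-10-(trimethylsilyl)dec-5-en-9-ynal | `O=C[C@@H](OCc1ccc(OC)cc1)[C@@H](C(=C)CO[Si](C)(C)C(C)(C)C)[C@H](O[Si](C)(C)C(C)(C)C)/C=C(/CO[Si](c1ccccc1)(c1ccccc1)C(C)(C)C)CCC#C[Si](C)(C)C` | intermediate
27 | (2S,3R,4R,5E)-4-(TBSO)-3-[3-(TBSO)prop-1-en-2-yl]-6-(TBDPSOCH2)-10-iodo-2-(PMBO)dec-5-en-9-ynal (key-step precursor) | `O=C[C@@H](OCc1ccc(OC)cc1)[C@@H](C(=C)CO[Si](C)(C)C(C)(C)C)[C@H](O[Si](C)(C)C(C)(C)C)/C=C(/CO[Si](c1ccccc1)(c1ccccc1)C(C)(C)C)CCC#CI` | intermediate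
28 | alkynylchromium dichloride from 27 (not isolated) | `O=C[C@@H](OCc1ccc(OC)cc1)[C@@H](C(=C)CO[Si](C)(C)C(C)(C)C)[C@H](O[Si](C)(C)C(C)(C)C)/C=C(/CO[Si](c1ccccc1)(c1ccccc1)C(C)(C)C)CCC#C[Cr](Cl)Cl` | intermediate
29 | (4E,6R,7R,8S,9S)-6-(TBSO)-7-[3-(TBSO)prop-1-en-2-yl]-4-(TBDPSOCH2)-8-(PMBO)cyclodec-4-en-1(10)-yn-9-ol (key-step product) | `COc1ccc(CO[C@H]2[C@@H](C(=C)CO[Si](C)(C)C(C)(C)C)[C@H](O[Si](C)(C)C(C)(C)C)/C=C(/CO[Si](c3ccccc3)(c3ccccc3)C(C)(C)C)CCC#C[C@@H]2O)cc1` | intermediate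
30 | (1(10)E,4E,6R,7R,8S,9R)-6-(TBSO)-7-[3-(TBSO)prop-1-en-2-yl]-4-(TBDPSOCH2)-8-(PMBO)-10-(tributylstannyl)cyclodeca-1(10),4-dien-9-ol (not isolated) | `COc1ccc(CO[C@H]2[C@@H](C(=C)CO[Si](C)(C)C(C)(C)C)[C@H](O[Si](C)(C)C(C)(C)C)/C=C(/CO[Si](c3ccccc3)(c3ccccc3)C(C)(C)C)CC/C=C(/[Sn](CCCC)(CCCC)CCCC)[C@@H]2O)cc1` | intermediate
31 | (1(10)E,4E,6R,7R,8S,9R)-10-iodo-6-(TBSO)-7-[3-(TBSO)prop-1-en-2-yl]-4-(TBDPSOCH2)-8-(PMBO)cyclodeca-1(10),4-dien-9-ol | `COc1ccc(CO[C@H]2[C@@H](C(=C)CO[Si](C)(C)C(C)(C)C)[C@H](O[Si](C)(C)C(C)(C)C)/C=C(/CO[Si](c3ccccc3)(c3ccccc3)C(C)(C)C)CC/C=C(/I)[C@@H]2O)cc1` | intermediate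
32 | methyl (1(10)E,4E,6R,7R,8S,9S)-9-hydroxy-6-(TBSO)-7-[3-(TBSO)prop-1-en-2-yl]-4-(TBDPSOCH2)-8-(PMBO)cyclodeca-1(10),4-diene-10-carboxylate | `COc1ccc(CO[C@H]2[C@@H](C(=C)CO[Si](C)(C)C(C)(C)C)[C@H](O[Si](C)(C)C(C)(C)C)/C=C(/CO[Si](c3ccccc3)(c3ccccc3)C(C)(C)C)CC/C=C(/C(=O)OC)[C@@H]2O)cc1` | intermediate
33 | methyl (1(10)E,4E,6R,7R,8S,9S)-9-acetoxy-6-(TBSO)-7-[3-(TBSO)prop-1-en-2-yl]-4-(TBDPSOCH2)-8-(PMBO)cyclodeca-1(10),4-diene-10-carboxylate | `COc1ccc(CO[C@H]2[C@@H](C(=C)CO[Si](C)(C)C(C)(C)C)[C@H](O[Si](C)(C)C(C)(C)C)/C=C(/CO[Si](c3ccccc3)(c3ccccc3)C(C)(C)C)CC/C=C(/C(=O)OC)[C@@H]2OC(C)=O)cc1` | intermediate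
34 | methyl (1(10)E,4E,6R,7R,8S,9S)-9-acetoxy-8-hydroxy-6-(TBSO)-7-[3-(TBSO)prop-1-en-2-yl]-4-(TBDPSOCH2)cyclodeca-1(10),4-diene-10-carboxylate | `O[C@H]1[C@@H](C(=C)CO[Si](C)(C)C(C)(C)C)[C@H](O[Si](C)(C)C(C)(C)C)/C=C(/CO[Si](c2ccccc2)(c2ccccc2)C(C)(C)C)CC/C=C(/C(=O)OC)[C@@H]1OC(C)=O` | intermediate
35 | methyl (1(10)E,4E,6R,7R,8S,9S)-9-acetoxy-8-(methacryloyloxy)-6-(TBSO)-7-[3-(TBSO)prop-1-en-2-yl]-4-(TBDPSOCH2)cyclodeca-1(10),4-diene-10-carboxylate | `C=C(C)C(=O)O[C@H]1[C@@H](C(=C)CO[Si](C)(C)C(C)(C)C)[C@H](O[Si](C)(C)C(C)(C)C)/C=C(/CO[Si](c2ccccc2)(c2ccccc2)C(C)(C)C)CC/C=C(/C(=O)OC)[C@@H]1OC(C)=O` | intermediate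
36 | methyl (1(10)E,4E,6R,7S,8S,9S)-9-acetoxy-6-hydroxy-7-(3-hydroxyprop-1-en-2-yl)-8-(methacryloyloxy)-4-(TBDPSOCH2)cyclodeca-1(10),4-diene-10-carboxylate | `C=C(C)C(=O)O[C@H]1[C@@H](C(=C)CO)[C@H](O)/C=C(/CO[Si](c2ccccc2)(c2ccccc2)C(C)(C)C)CC/C=C(/C(=O)OC)[C@@H]1OC(C)=O` | intermediate
37 | methyl (1(10)E,4E,6R,7S,8S,9S)-9-acetoxy-6-hydroxy-8-(methacryloyloxy)-7-(3-oxoprop-1-en-2-yl)-4-(TBDPSOCH2)cyclodeca-1(10),4-diene-10-carboxylate (not isolated) | `C=C(C)C(=O)O[C@H]1[C@@H](C(=C)C=O)[C@H](O)/C=C(/CO[Si](c2ccccc2)(c2ccccc2)C(C)(C)C)CC/C=C(/C(=O)OC)[C@@H]1OC(C)=O` | intermediate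
38 | C12 lactol of 37 (O6 bonded to C12, both C12 epimers; not isolated) | `C=C(C)C(=O)O[C@H]1[C@H]2C(=C)C(O)O[C@@H]2/C=C(/CO[Si](c3ccccc3)(c3ccccc3)C(C)(C)C)CC/C=C(/C(=O)OC)[C@@H]1OC(C)=O` | intermediate
39 | methyl (1(10)E,4E,6R,7S,8S,9S)-9-acetoxy-8-(methacryloyloxy)-15-(TBDPSO)germacra-1(10),4,11(13)-trien-12,6-olid-14-oate | `C=C(C)C(=O)O[C@H]1[C@H]2C(=C)C(=O)O[C@@H]2/C=C(/CO[Si](c3ccccc3)(c3ccccc3)C(C)(C)C)CC/C=C(/C(=O)OC)[C@@H]1OC(C)=O` | intermediate
40 | methyl (1(10)E,4E,6R,7S,8S,9S)-9-acetoxy-15-hydroxy-8-(methacryloyloxy)germacra-1(10),4,11(13)-trien-12,6-olid-14-oate (CNP0179134.2) | `C=C(C)C(=O)O[C@H]1[C@H]2C(=C)C(=O)O[C@@H]2/C=C(/CO)CC/C=C(/C(=O)OC)[C@@H]1OC(C)=O` | target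

Total step count: 27. Longest linear sequence: 25 steps from dimethyl (S)-malate (steps 1–4, 6–13 and 15–27); steps 5 and 14 prepare the two side fragments.

Steps most likely to fail, in order: step 19, step 20, step 25.

Step 19 may suffer from poor facial selectivity in the carbonyl addition, the conformation of the closing ring overriding the chromium chelate and delivering the C9 epimer (competing intermolecular coupling would be met by higher dilution). Fallback: starting again from 27, the closure is run without trying to bias the addition and the (9R)-epimeric cyclodecenynol F1 is taken on. Mitsunobu esterification (4-nitrobenzoic acid, PPh3, DIAD, THF, 0 °C to rt) inverts the activated propargylic centre and gives the (9S)-4-nitrobenzoate F2. Methanolysis (K2CO3, MeOH, 0 °C) returns the route to 29.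

Step 20 may lose regiocontrol in the hydrometalation, tin being delivered to C1 as well as to C10. Fallback: from 29, Dess–Martin oxidation gives the cyclodecenynone F3. Palladium-catalysed hydrostannation of this ynone (Bu3SnH, Pd(PPh3)4, THF, 0 °C) is governed by the carbonyl group, hydrogen adding to the β-carbon C1 and tin to the α-carbon C10 in a syn sense, to give the α-stannyl enone F4. CBS reduction ((S)-2-methyl-CBS-oxazaborolidine, catecholborane, −78 °C), with the stannylated alkenyl flank expected to act as the large group, should return the carbinol with the C9 configuration of 30. Compound 30 is then iodinated as in the second half of step 20.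

Step 25 may fail through loss of the TBDPS ether alongside the TBS ethers, or through incomplete cleavage of the hindered C6 TBS ether before the TBDPS ether starts to go. Fallback: from 35, all three silyl ethers are removed (HF·pyridine, THF, rt, prolonged) to give the 6,12,15-triol F5. TEMPO/PhI(OAc)2 then oxidises both primary allylic alcohols, closing the lactone and leaving C15 as an enal in the 15-oxo lactone F6. Luche reduction (NaBH4, CeCl3·7H2O, MeOH, −78 °C) reduces only the aldehyde in a 1,2 sense and arrives at the target 40.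

Further compounds
F1 | step 19 | (4E,6R,7R,8S,9R)-6-(TBSO)-7-[3-(TBSO)prop-1-en-2-yl]-4-(TBDPSOCH2)-8-(PMBO)cyclodec-4-en-1(10)-yn-9-ol (9-epimer of 29) | `COc1ccc(CO[C@H]2[C@@H](C(=C)CO[Si](C)(C)C(C)(C)C)[C@H](O[Si](C)(C)C(C)(C)C)/C=C(/CO[Si](c3ccccc3)(c3ccccc3)C(C)(C)C)CCC#C[C@H]2O)cc1`
F2 | step 19 | (4E,6R,7R,8S,9S)-6-(TBSO)-7-[3-(TBSO)prop-1-en-2-yl]-4-(TBDPSOCH2)-8-(PMBO)cyclodec-4-en-1(10)-yn-9-yl 4-nitrobenzoate | `COc1ccc(CO[C@H]2[C@@H](C(=C)CO[Si](C)(C)C(C)(C)C)[C@H](O[Si](C)(C)C(C)(C)C)/C=C(/CO[Si](c3ccccc3)(c3ccccc3)C(C)(C)C)CCC#C[C@@H]2OC(=O)c4ccc([N+](=O)[O-])cc4)cc1`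
F3 | step 20 | (4E,6R,7R,8S)-6-(TBSO)-7-[3-(TBSO)prop-1-en-2-yl]-4-(TBDPSOCH2)-8-(PMBO)cyclodec-4-en-1(10)-yn-9-one | `COc1ccc(CO[C@H]2[C@@H](C(=C)CO[Si](C)(C)C(C)(C)C)[C@H](O[Si](C)(C)C(C)(C)C)/C=C(/CO[Si](c3ccccc3)(c3ccccc3)C(C)(C)C)CCC#CC2=O)cc1`
F4 | step 20 | (1(10)E,4E,6R,7R,8S)-6-(TBSO)-7-[3-(TBSO)prop-1-en-2-yl]-4-(TBDPSOCH2)-8-(PMBO)-10-(tributylstannyl)cyclodeca-1(10),4-dien-9-one | `COc1ccc(CO[C@H]2[C@@H](C(=C)CO[Si](C)(C)C(C)(C)C)[C@H](O[Si](C)(C)C(C)(C)C)/C=C(/CO[Si](c3ccccc3)(c3ccccc3)C(C)(C)C)CC/C=C(/[Sn](CCCC)(CCCC)CCCC)C2=O)cc1`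
F5 | step 25 | methyl (1(10)E,4E,6R,7S,8S,9S)-9-acetoxy-6-hydroxy-4-(hydroxymethyl)-7-(3-hydroxyprop-1-en-2-yl)-8-(methacryloyloxy)cyclodeca-1(10),4-diene-10-carboxylate | `C=C(C)C(=O)O[C@H]1[C@@H](C(=C)CO)[C@H](O)/C=C(/CO)CC/C=C(/C(=O)OC)[C@@H]1OC(C)=O`
F6 | step 25 | methyl (1(10)E,4E,6R,7S,8S,9S)-9-acetoxy-8-(methacryloyloxy)-15-oxogermacra-1(10),4,11(13)-trien-12,6-olid-14-oate | `C=C(C)C(=O)O[C@H]1[C@H]2C(=C)C(=O)O[C@@H]2/C=C(/C=O)CC/C=C(/C(=O)OC)[C@@H]1OC(C)=O`
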